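**Plan**
- Retrosynthesis first cuts the cinnamoyl–N amide (macrolactam), then the aryl C8–vinyl bond (Stille), the acryloyl–N amide and the C9b–CH=CH alkene (Z-olefination of a C9b aldehyde). This leaves a brominated tricyclic keto aldehyde.
- The enabling feature is the β-aryloxy ketone O5–C4a–C4–C3(=O) of the cis-fused cyclohexanone/dihydrofuran. It is cut at C3–C4 (Claisen-type acylation) and at O5–C4a (oxa-Michael), giving a phenol whose benzylic quaternary carbon C9b carries a propanoate, an acrylate and a formyl group.
- The phenol oxygen and that formyl carbon are 1,4-related, so both are stored as a benzofuran-2(3H)-one/lactol ring that is not in the target. It acidifies the C–H used to build C9b and is opened in the key step.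
- Forward: the quaternary carbon is built on 5-bromobenzofuranone (formylation, asymmetric Michael addition, Wittig) and the lactone is reduced to the lactol. One pot then opens the lactol, closes the dihydrofuran and closes the cyclohexanone. The Z-acrylic acid, the amide to the butyl-end nitrogen of a bis-Boc spermidine, the Z-cinnamate and the 20-membered lactam follow.
- Stereochemistry: C9b (S) comes from the catalytic asymmetric Michael addition, and C4a (R) from the enforced cis ring fusion in the cascade. The two Z-alkenes come from a Still–Gennari olefination and a configurationally defined Z-alkenylstannane.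

Key step: step 5

Assumption: 5-bromo-1-benzofuran-2(3H)-one, the N1,N5-bis-Boc spermidine and ethyl (Z)-3-(tributylstannyl)acrylate are taken as purchasable; the first is otherwise one lactonisation away from 2-(5-bromo-2-hydroxyphenyl)acetic acid.

**Step 1**
Reactants: 1 5-bromo-1-benzofuran-2(3H)-one; 2 N,N-dimethylformamide dimethyl acetal
Product: 4 5-bromo-3-(hydroxymethylidene)-1-benzofuran-2(3H)-one, via enaminone 3 (not isolated)
Conditions: 2 (1.5 equiv), PhMe, 80 °C; then 2 M HCl, THF, rt
Reagents that add atoms: water O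
Why: Aminomethylenation of the acidic lactone CH2 with the amide acetal and acid hydrolysis of the enaminone (a formylation) should give the enolised 3-formyl lactone, a cyclic 1,3-dicarbonyl C–H acid that can take up only one Michael acceptor.

**Step 2**
Reactants: 4 5-bromo-3-(hydroxymethylidene)-1-benzofuran-2(3H)-one; 5 methyl acrylate
Product: 6 methyl 3-[(3S)-5-bromo-3-formyl-2-oxo-2,3-dihydro-1-benzofuran-3-yl]propanoate
Conditions: 5 (5 equiv), 1-[3,5-bis(trifluoromethyl)phenyl]-3-(9-deoxy-epi-quinin-9-yl or 9-deoxy-epi-quinidin-9-yl)thiourea (10 mol%, the pseudoenantiomer that gives 3S), PhMe, 0 °C → rt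
Reagents that add atoms: none
Why: In this organocatalytic asymmetric Michael addition the quinuclidine holds the enolate of 4 and the thiourea activates the acrylate, so that C–C bond formation on one face of the planar enolate should set the quaternary centre (the later C9b) as S.

**Step 3**
Reactants: 6 methyl 3-[(3S)-5-bromo-3-formyl-2-oxo-2,3-dihydro-1-benzofuran-3-yl]propanoate; 7 tert-butyl (triphenyl-λ5-phosphanylidene)acetate
Product: 8 tert-butyl (2E)-3-[(3R)-5-bromo-3-(3-methoxy-3-oxopropyl)-2-oxo-2,3-dihydro-1-benzofuran-3-yl]prop-2-enoate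
Conditions: 7 (1.2 equiv), PhMe, 60 °C
Reagents that add atoms: none
Why: Wittig olefination of the non-enolisable aldehyde with a stabilised ylide should give the (E)-enoate, whose geometry is irrelevant because both alkene carbons become sp3 in step 5, and it leaves the quaternary centre untouched (the descriptor changes to R only by priority).

**Step 4**
Reactants: 8 tert-butyl (2E)-3-[(3R)-5-bromo-3-(3-methoxy-3-oxopropyl)-2-oxo-2,3-dihydro-1-benzofuran-3-yl]prop-2-enoate
Product: 9 tert-butyl (2E)-3-[(3R)-5-bromo-2-hydroxy-3-(3-methoxy-3-oxopropyl)-2,3-dihydro-1-benzofuran-3-yl]prop-2-enoate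
Conditions: LiAlH(OtBu)3 (1.2 equiv), THF, −40 → 0 °C; aq. potassium sodium tartrate
Reagents that add atoms: none
Why: Chemoselective partial reduction of the aryl lactone (an activated phenolic ester) by the bulky alkoxy hydride should stop at the lactol aluminate and spare the methyl ester and the tert-butyl enoate; the new hemiacetal carbon forms as both epimers, which does not matter.

**Step 5**
Reactants: 9 tert-butyl (2E)-3-[(3R)-5-bromo-2-hydroxy-3-(3-methoxy-3-oxopropyl)-2,3-dihydro-1-benzofuran-3-yl]prop-2-enoate
Product: 12 tert-butyl (4aR,9bS)-8-bromo-9b-formyl-3-oxo-1,2,3,4,4a,9b-hexahydrodibenzo[b,d]furan-4-carboxylate, via phenoxide aldehyde 10 (not isolated), via oxa-Michael adduct 11 (not isolated)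
Conditions: KOtBu (2.5 equiv), THF (0.02 M), −20 °C → rt; then AcOH
Reagents that add atoms: none
Why: tert-Butoxide opens the lactol 9 to the phenoxide aldehyde 10, the phenoxide adds 5-exo-trig to the tert-butyl enoate (oxa-Michael) to give the ester enolate of 11, and this enolate attacks the methyl ester 6-exo-trig (Dieckmann condensation), so that the C3–C4 bond closes the cyclohexanone, methoxide leaves and deprotonation of the β-keto ester makes the sequence irreversible. The closest known reaction type is the tandem oxa-Michael/Dieckmann condensation (Michael-initiated ring closure) used for 3-oxotetrahydrofurans. The new centre C4a is controlled by the existing quaternary centre C9b: only the epimer with the acetate arm cis to the propanoate arm can reach the ester, the trans epimer returns through retro-oxa-Michael, and a trans-fused hexahydrodibenzofuran is too strained to form. The step needs regioselectivity between the two possible Claisen directions and chemoselectivity towards the freed aldehyde; the first is secured by the tert-butyl ester, a poor acyl acceptor, and by site-specific generation of the enolate at C4, the second by the fact that either enolate could only close a four-membered ring onto the non-enolisable aldehyde. C9b is not touched, and C4 is left as an epimer/enol mixture that is erased on decarboxylation.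

**Step 6**
Reactants: 12 tert-butyl (4aR,9bS)-8-bromo-9b-formyl-3-oxo-1,2,3,4,4a,9b-hexahydrodibenzo[b,d]furan-4-carboxylate; 13 methyl [bis(2,2,2-trifluoroethoxy)phosphoryl]acetate
Product: 14 tert-butyl (4aR,9bS)-8-bromo-9b-[(1Z)-3-methoxy-3-oxoprop-1-en-1-yl]-3-oxo-1,2,3,4,4a,9b-hexahydrodibenzo[b,d]furan-4-carboxylate
Conditions: 13 (1.5 equiv), KN(SiMe3)2 (2.5 equiv), 18-crown-6 (5 equiv), THF, −78 °C
Reagents that add atoms: none
Why: Still–Gennari olefination of the neopentyl aldehyde under kinetic control should give the (Z)-enoate, the extra base holding the β-keto ester as its inert potassium enolate.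

**Step 7**
Reactants: 14 tert-butyl (4aR,9bS)-8-bromo-9b-[(1Z)-3-methoxy-3-oxoprop-1-en-1-yl]-3-oxo-1,2,3,4,4a,9b-hexahydrodibenzo[b,d]furan-4-carboxylate
Product: 17 (2Z)-3-[(4aR,9bS)-8-bromo-3-oxo-1,2,3,4,4a,9b-hexahydrodibenzo[b,d]furan-9b-yl]prop-2-enoic acid, via acid ester 15 (not isolated), via keto diacid 16 (not isolated)
Conditions: LiOH (3 equiv), THF–H2O, 0 °C → rt; 1 M HCl to pH 3; then CF3CO2H–CH2Cl2 (1:3), rt → 35 °C
Reagents that add atoms: lithium hydroxide [Li+].[OH-]
Why: Saponification of the methyl ester (the β-keto ester is masked as its enolate and the tert-butyl ester resists hydroxide) followed by acidolysis of the tert-butyl ester and decarboxylation of the β-keto acid should give the keto acid without touching C4a, C9b or the Z-alkene.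

**Step 8**
Reactants: 17 (2Z)-3-[(4aR,9bS)-8-bromo-3-oxo-1,2,3,4,4a,9b-hexahydrodibenzo[b,d]furan-9b-yl]prop-2-enoic acid; 18 tert-butyl (4-aminobutyl){3-[(tert-butoxycarbonyl)amino]propyl}carbamate
Product: 19 tert-butyl [4-({(2Z)-3-[(4aR,9bS)-8-bromo-3-oxo-1,2,3,4,4a,9b-hexahydrodibenzo[b,d]furan-9b-yl]prop-2-enoyl}amino)butyl]{3-[(tert-butoxycarbonyl)amino]propyl}carbamate
Conditions: EDC·HCl, HOBt, i-Pr2NEt, CH2Cl2, 0 °C → rt
Reagents that add atoms: none
Why: Carbodiimide/HOBt amide coupling engages the only free amine of 18, the primary butyl-end nitrogen, so the acryloyl group is placed on the four-carbon side of the spermidine.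

**Step 9**
Reactants: 19 bromo amide from step 8; 20 ethyl (2Z)-3-(tributylstannyl)prop-2-enoate
Product: 21 the analogue of 19 in which Br at C8 is replaced by a (1Z)-3-ethoxy-3-oxoprop-1-en-1-yl group
Conditions: 20 (1.5 equiv), Pd(PPh3)4 (10 mol%), CuI (20 mol%), CsF (2 equiv), DMF, 45 °C
Reagents that add atoms: none
Why: Stille cross-coupling of the aryl bromide with the (Z)-alkenylstannane, accelerated by CuI and CsF, should proceed with retention of the alkene geometry and so install the (Z)-cinnamate, while the carbamates, the amide and the ketone are inert.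

**Step 10**
Reactants: 21 (Z)-cinnamate ethyl ester from step 9
Product: 23 seco amino acid: the (Z)-cinnamic acid of 21 with both spermidine nitrogens deprotected (isolated as its trifluoroacetate salt), via Boc-protected acid 22 (not isolated)
Conditions: LiOH (3 equiv), THF–MeOH–H2O, 0 °C → rt; 1 M HCl to pH 4; then CF3CO2H–CH2Cl2 (1:4), 0 °C, dark
Reagents that add atoms: lithium hydroxide [Li+].[OH-]
Why: Ester saponification and then acidolytic removal of both Boc groups (cold and in the dark, to avoid acid-mediated Z to E isomerisation of the electron-rich cinnamic acid) should give the seco amino acid.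

**Step 11**
Reactants: 23 seco amino acid
Product: 24 target macrolactam CNP0415009.2
Conditions: slow addition of 23 to EDC·HCl (3 equiv), HOAt (3 equiv), i-Pr2NEt (6 equiv), CH2Cl2–DMF (9:1), 0.5 mM, 0 °C → rt
Reagents that add atoms: none
Why: High-dilution macrolactamisation through the HOAt active ester should close the 20-membered ring at the primary propyl-end amine, which is acylated in preference to the hindered acyclic secondary amine as in primary-selective acylations of spermidine; no stereocentre is formed and the secondary amine stays free.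

**Compound list**
1 | 5-bromo-1-benzofuran-2(3H)-one | O=C1Cc2cc(Br)ccc2O1 | starting material
2 | N,N-dimethylformamide dimethyl acetal | COC(OC)N(C)C | starting material
3 | 5-bromo-3-[(dimethylamino)methylidene]-1-benzofuran-2(3H)-one (not isolated) | CN(C)C=C1C(=O)Oc2ccc(Br)cc12 | intermediate
4 | 5-bromo-3-(hydroxymethylidene)-1-benzofuran-2(3H)-one (enol of the 3-formyl lactone) | OC=C1C(=O)Oc2ccc(Br)cc12 | intermediate
5 | methyl acrylate | C=CC(=O)OC | starting material
6 | methyl 3-[(3S)-5-bromo-3-formyl-2-oxo-2,3-dihydro-1-benzofuran-3-yl]propanoate | COC(=O)CC[C@]1(C=O)C(=O)Oc2ccc(Br)cc21 | intermediate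
7 | tert-butyl (triphenyl-λ5-phosphanylidene)acetate | CC(C)(C)OC(=O)C=P(c1ccccc1)(c1ccccc1)c1ccccc1 | starting material
8 | tert-butyl (2E)-3-[(3R)-5-bromo-3-(3-methoxy-3-oxopropyl)-2-oxo-2,3-dihydro-1-benzofuran-3-yl]prop-2-enoate | COC(=O)CC[C@]1(/C=C/C(=O)OC(C)(C)C)C(=O)Oc2ccc(Br)cc21 | intermediate
9 | tert-butyl (2E)-3-[(3R)-5-bromo-2-hydroxy-3-(3-methoxy-3-oxopropyl)-2,3-dihydro-1-benzofuran-3-yl]prop-2-enoate (lactol, both C2 epimers) | COC(=O)CC[C@]1(/C=C/C(=O)OC(C)(C)C)C(O)Oc2ccc(Br)cc21 | intermediate
10 | 1-tert-butyl 7-methyl (2E,4R)-4-(5-bromo-2-hydroxyphenyl)-4-formylhept-2-enedioate (present as the phenoxide, not isolated) | COC(=O)CC[C@@](C=O)(/C=C/C(=O)OC(C)(C)C)c1cc(Br)ccc1O | intermediate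
11 | tert-butyl [(2R,3S)-5-bromo-3-formyl-3-(3-methoxy-3-oxopropyl)-2,3-dihydro-1-benzofuran-2-yl]acetate (present as the ester enolate, not isolated) | COC(=O)CC[C@]1(C=O)c2cc(Br)ccc2O[C@@H]1CC(=O)OC(C)(C)C | intermediate
12 | tert-butyl (4aR,9bS)-8-bromo-9b-formyl-3-oxo-1,2,3,4,4a,9b-hexahydrodibenzo[b,d]furan-4-carboxylate (C4 epimers and enol) | O=C1CC[C@]2(C=O)c3cc(Br)ccc3O[C@@H]2C1C(=O)OC(C)(C)C | intermediate
13 | methyl [bis(2,2,2-trifluoroethoxy)phosphoryl]acetate | COC(=O)CP(=O)(OCC(F)(F)F)OCC(F)(F)F | starting material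
14 | tert-butyl (4aR,9bS)-8-bromo-9b-[(1Z)-3-methoxy-3-oxoprop-1-en-1-yl]-3-oxo-1,2,3,4,4a,9b-hexahydrodibenzo[b,d]furan-4-carboxylate | O=C1CC[C@]2(/C=C\C(=O)OC)c3cc(Br)ccc3O[C@@H]2C1C(=O)OC(C)(C)C | intermediate
15 | (2Z)-3-[(4aR,9bS)-8-bromo-4-(tert-butoxycarbonyl)-3-oxo-1,2,3,4,4a,9b-hexahydrodibenzo[b,d]furan-9b-yl]prop-2-enoic acid (not isolated) | O=C1CC[C@]2(/C=C\C(=O)O)c3cc(Br)ccc3O[C@@H]2C1C(=O)OC(C)(C)C | intermediate
16 | (4aR,9bS)-8-bromo-9b-[(1Z)-2-carboxyethenyl]-3-oxo-1,2,3,4,4a,9b-hexahydrodibenzo[b,d]furan-4-carboxylic acid (not isolated) | O=C1CC[C@]2(/C=C\C(=O)O)c3cc(Br)ccc3O[C@@H]2C1C(=O)O | intermediate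
17 | (2Z)-3-[(4aR,9bS)-8-bromo-3-oxo-1,2,3,4,4a,9b-hexahydrodibenzo[b,d]furan-9b-yl]prop-2-enoic acid | O=C1CC[C@]2(/C=C\C(=O)O)c3cc(Br)ccc3O[C@@H]2C1 | intermediate
18 | tert-butyl (4-aminobutyl){3-[(tert-butoxycarbonyl)amino]propyl}carbamate (N1,N5-bis-Boc spermidine, butyl-end amine free) | NCCCCN(CCCNC(=O)OC(C)(C)C)C(=O)OC(C)(C)C | starting material
19 | tert-butyl [4-({(2Z)-3-[(4aR,9bS)-8-bromo-3-oxo-1,2,3,4,4a,9b-hexahydrodibenzo[b,d]furan-9b-yl]prop-2-enoyl}amino)butyl]{3-[(tert-butoxycarbonyl)amino]propyl}carbamate | O=C1CC[C@]2(/C=C\C(=O)NCCCCN(CCCNC(=O)OC(C)(C)C)C(=O)OC(C)(C)C)c3cc(Br)ccc3O[C@@H]2C1 | intermediate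
20 | ethyl (2Z)-3-(tributylstannyl)prop-2-enoate | CCCC[Sn](CCCC)(CCCC)/C=C\C(=O)OCC | starting material
21 | analogue of 19 with a (1Z)-3-ethoxy-3-oxoprop-1-en-1-yl group in place of Br at C8, (4aR,9bS) | O=C1CC[C@]2(/C=C\C(=O)NCCCCN(CCCNC(=O)OC(C)(C)C)C(=O)OC(C)(C)C)c3cc(/C=C\C(=O)OCC)ccc3O[C@@H]2C1 | intermediate
22 | the (Z)-cinnamic acid corresponding to 21, both Boc groups in place (not isolated) | O=C1CC[C@]2(/C=C\C(=O)NCCCCN(CCCNC(=O)OC(C)(C)C)C(=O)OC(C)(C)C)c3cc(/C=C\C(=O)O)ccc3O[C@@H]2C1 | intermediate
23 | seco amino acid: (2Z)-3-[(4aR,9bS)-9b-{(1Z)-3-[(4-{[3-aminopropyl]amino}butyl)amino]-3-oxoprop-1-en-1-yl}-3-oxo-hexahydrodibenzo[b,d]furan-8-yl]prop-2-enoic acid | O=C1CC[C@]2(/C=C\C(=O)NCCCCNCCCN)c3cc(/C=C\C(=O)O)ccc3O[C@@H]2C1 | intermediate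
24 | CNP0415009.2: 20-membered bis-lactam in which the (Z)-acryloyl group on C9b and the (Z)-acryloyl group on C8 of (4aR,9bS)-3-oxo-1,2,3,4,4a,9b-hexahydrodibenzo[b,d]furan are amide-linked to the butyl-end and the propyl-end nitrogen of spermidine, secondary amine free | O=C1CC[C@]23/C=C\C(=O)NCCCCNCCCNC(=O)/C=C\c4ccc(c2c4)O[C@@H]3C1 | target

**Step count and risks**
Total step count: 11. Longest linear sequence: 11 (the route is linear).

The three steps most likely to fail:

1. Step 2. The addition may proceed with insufficient facial discrimination, or stall on the weakly electrophilic acrylate while the adduct loses its formyl group by retro-Claisen cleavage. The fallback sets out from 4: addition of 5 under an achiral tertiary amine (DABCO, MeCN) gives the racemic Michael adduct F1, and the Wittig reaction with 7 gives the racemic enoate F2. The enantiomers of F2 are then separated by preparative chromatography on a chiral stationary phase; the (R)-enantiomer is compound 8, where the route is rejoined.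

2. Step 5. The aldehyde set free beside strongly basic enolates may be consumed by intermolecular aldol addition, and any over-reduction in step 4 would feed the cascade the wrong oxidation level. The fallback sets out from 8: NaBH4 in THF–MeOH reduces only the aryl lactone, fully, to the phenol primary alcohol F3. KOtBu in THF then runs the same oxa-Michael/Dieckmann closure with no aldehyde present and gives the hydroxymethyl β-keto ester F4. Oxidation of the neopentyl alcohol with 1,1,1-triacetoxy-1,1-dihydro-1,2-benziodoxol-3(1H)-one returns to compound 12.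

3. Step 11. Acylation of the secondary amine (a 16-membered tertiary lactam) or oligomerisation may compete with closure at the primary amine. The fallback sets out from 23: one equivalent of aqueous formaldehyde ties the propyl-end and the internal nitrogen together as a six-membered aminal, the hexahydropyrimidine amino acid F5, which has a single acylatable N–H. EDC·HCl/HOAt macrolactamisation at that ring nitrogen gives the bridged macrolactam F6. Capture of the methylene bridge with dimedone (pyridine, EtOH, 50 °C; Knoevenagel-type scavenging of formaldehyde, which does not touch the ketone) returns to compound 24.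

**Further compounds**
F1 | step 2 | methyl 3-(5-bromo-3-formyl-2-oxo-2,3-dihydro-1-benzofuran-3-yl)propanoate, racemate | COC(=O)CCC1(C=O)C(=O)Oc2ccc(Br)cc21
F2 | step 2 | tert-butyl (2E)-3-[5-bromo-3-(3-methoxy-3-oxopropyl)-2-oxo-2,3-dihydro-1-benzofuran-3-yl]prop-2-enoate, racemate | COC(=O)CCC1(/C=C/C(=O)OC(C)(C)C)C(=O)Oc2ccc(Br)cc21
F3 | step 5 | 1-tert-butyl 7-methyl (2E,4R)-4-(5-bromo-2-hydroxyphenyl)-4-(hydroxymethyl)hept-2-enedioate | COC(=O)CC[C@@](CO)(/C=C/C(=O)OC(C)(C)C)c1cc(Br)ccc1O
F4 | step 5 | tert-butyl (4aR,9bR)-8-bromo-9b-(hydroxymethyl)-3-oxo-1,2,3,4,4a,9b-hexahydrodibenzo[b,d]furan-4-carboxylate | O=C1CC[C@]2(CO)c3cc(Br)ccc3O[C@@H]2C1C(=O)OC(C)(C)C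
F5 | step 11 | seco acid 23 with the propyl-end and internal nitrogens bridged by CH2 (hexahydropyrimidine) | O=C1CC[C@]2(/C=C\C(=O)NCCCCN4CNCCC4)c3cc(/C=C\C(=O)O)ccc3O[C@@H]2C1
F6 | step 11 | macrolactam 24 carrying an N–CH2–N methylene bridge between the cinnamamide nitrogen and the internal nitrogen | O=C1CC[C@]23/C=C\C(=O)NCCCCN5CN(CCC5)C(=O)/C=C\c4ccc(c2c4)O[C@@H]3C1
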